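**Retrosynthetic overview**

1. Numbering (daucane): five-membered ring C1–C2–C3–C4–C5, seven-membered ring C1–C5–C6–C7–C8–C9–C10; C1 quaternary (CH3 = C15), C4 = C(OH)(i-Pr), C5 = fusion CH, C6 = CH–O-aroyl, C8(CH3 = C14)=C9, C10 = CH–O-angeloyl; β is the face of C15.
2. Endgame: aroyl ester at O6 and angelate at O10 by acylation; C6–OH from a C6 ketone by reduction directed by the 4β-OH; C10–O from C10–B with retention.
3. Key disconnection C10–C1: Cope (divinylcyclopropane–cycloheptadiene) rearrangement of a cis-1,2-dialkenylcyclopropane whose temporary bond C6–C8 (cyclopropane C6–C7–C8) is cleaved as the seven-membered ring closes. The enabling feature is that, in the seven-membered ring, the C8=C9 double bond and the oxygenated carbon C6 (enol form C5=C6) are separated only by the methylene C7 and flanked by C10 and C1, i.e. a masked cyclohepta-1,4-diene.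
4. The cyclopropane comes from an intramolecular carbenoid cyclopropanation through a temporary δ-lactone anchored on O4, which relays the C4 configuration to C6/C8 and from there to C1 and C10; the cyclopentene C1–C5 comes from (S)-terpinen-4-ol by ozonolysis/aldol ring contraction.
5. Ring order: five-membered ring (step 2), temporary lactone and cyclopropane (step 9), seven-membered ring (step 12).

Key step: step 12

Remark: (S)-terpinen-4-ol is assumed to be used in high enantiomeric purity; its carbinol carbon becomes C4 and is the only source of absolute configuration.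

**Route**

Step 1
Reactants: 1 (S)-terpinen-4-ol; 2 triethylsilyl trifluoromethanesulfonate
Product: 3 (S)-terpinen-4-yl triethylsilyl ether
Conditions: Et3SiOTf, 2,6-lutidine, CH2Cl2, 0 °C to rt
Reagents that add atoms: triethylsilyl trifluoromethanesulfonate 2, CC[Si](CC)(CC)OS(=O)(=O)C(F)(F)F
Why: Silylation of a tertiary alcohol with a silyl triflate and a hindered pyridine base is standard, and the ether keeps the C4 oxygen from leaving or triggering retro-aldol cleavage in step 2; C4 is carried over unchanged from 1.

Step 2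
Reactants: 3 (S)-terpinen-4-yl triethylsilyl ether; 4 ozone
Product: 7 (5R)-2-methyl-5-(propan-2-yl)-5-(triethylsilyloxy)cyclopent-1-ene-1-carbaldehyde, via ozonide 5 (not isolated), via keto aldehyde 6 (not isolated)
Conditions: O3, CH2Cl2, −78 °C; Me2S, −78 °C to rt; then Bn2NH·CF3CO2H (0.3 equiv), toluene, 50 °C
Reagents that add atoms: ozone 4, [O-][O+]=O
Why: Ozonolysis (Criegee mechanism) with reductive work-up opens the trisubstituted alkene, and amine-salt-catalysed intramolecular aldol condensation through the aldehyde enamine (5-enolexo attack on the methyl ketone) should close the cyclopentene and dehydrate towards C1, because the free aldol hydroxyl is lost more readily than the hindered silyloxy group at C4; no new stereocentre is formed.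

Step 3
Reactants: 7 (5R)-2-methyl-5-(propan-2-yl)-5-(triethylsilyloxy)cyclopent-1-ene-1-carbaldehyde; 8 methylmagnesium bromide
Product: 9 1-[(5R)-2-methyl-5-(propan-2-yl)-5-(triethylsilyloxy)cyclopent-1-en-1-yl]ethan-1-ol (both carbinol epimers)
Conditions: MeMgBr, THF, −78 to 0 °C; aq. NH4Cl
Reagents that add atoms: methylmagnesium bromide 8, C[Mg]Br
Why: Grignard 1,2-addition to the enal (the β-carbon is fully substituted) supplies C7; the carbinol centre forms as a mixture that is of no consequence because it is oxidised in step 4.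

Step 4
Reactants: 9 1-[(5R)-2-methyl-5-(propan-2-yl)-5-(triethylsilyloxy)cyclopent-1-en-1-yl]ethan-1-ol
Product: 10 1-[(5R)-2-methyl-5-(propan-2-yl)-5-(triethylsilyloxy)cyclopent-1-en-1-yl]ethan-1-one
Conditions: Dess–Martin periodinane, NaHCO3, CH2Cl2, 0 °C to rt
Reagents that add atoms: none
Why: Dess–Martin oxidation of a secondary allylic alcohol under buffered conditions leaves the tertiary silyl ether and the tetrasubstituted alkene untouched.

Step 5
Reactants: 10 1-[(5R)-2-methyl-5-(propan-2-yl)-5-(triethylsilyloxy)cyclopent-1-en-1-yl]ethan-1-one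
Product: 11 1-[(5R)-5-hydroxy-2-methyl-5-(propan-2-yl)cyclopent-1-en-1-yl]ethan-1-one
Conditions: Bu4NF, THF, 0 °C to rt
Reagents that add atoms: none
Why: Fluoride desilylation frees the tertiary C4 hydroxyl that anchors the temporary tether; retro-aldol cleavage is not possible because C5 is sp2.

Step 6
Reactants: 11 1-[(5R)-5-hydroxy-2-methyl-5-(propan-2-yl)cyclopent-1-en-1-yl]ethan-1-one; 12 propanoic anhydride
Product: 13 (1R)-2-acetyl-3-methyl-1-(propan-2-yl)cyclopent-2-en-1-yl propanoate
Conditions: (EtCO)2O, DMAP (1 equiv), Et3N, CH2Cl2, 40 °C, prolonged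
Reagents that add atoms: propanoic anhydride 12, CCC(=O)OC(=O)CC
Why: DMAP-catalysed acyl transfer (Steglich-type acylation) esterifies the hindered tertiary alcohol and installs the three carbons that become C9, C8 and C14.

Step 7
Reactants: 13 (1R)-2-acetyl-3-methyl-1-(propan-2-yl)cyclopent-2-en-1-yl propanoate; 14 tert-butyldimethylsilyl trifluoromethanesulfonate
Product: 15 (1R)-2-[1-(tert-butyldimethylsilyloxy)ethenyl]-3-methyl-1-(propan-2-yl)cyclopent-2-en-1-yl propanoate
Conditions: t-BuMe2SiOTf, Et3N, CH2Cl2, −78 to 0 °C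
Reagents that add atoms: tert-butyldimethylsilyl trifluoromethanesulfonate 14, CC(C)(C)[Si](C)(C)OS(=O)(=O)C(F)(F)F
Why: Soft enolisation of the methyl ketone gives the cross-conjugated 2-silyloxydiene (enol ether C6=C7) while the ester is not enolised, and masking the ketone removes the only electrophile that the ester enolate of step 8 could attack.

Step 8
Reactants: 15 (1R)-2-[1-(tert-butyldimethylsilyloxy)ethenyl]-3-methyl-1-(propan-2-yl)cyclopent-2-en-1-yl propanoate; 16 2,2,2-trifluoroethyl trifluoroacetate; 17 4-acetamidobenzenesulfonyl azide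
Product: 19 (1R)-2-[1-(tert-butyldimethylsilyloxy)ethenyl]-3-methyl-1-(propan-2-yl)cyclopent-2-en-1-yl 2-diazopropanoate, via trifluoroacetyl ester 18 (not isolated)
Conditions: LiN(SiMe3)2, THF, −78 °C; CF3CO2CH2CF3, −78 °C; then 4-AcNHC6H4SO2N3, Et3N, MeCN, rt
Reagents that add atoms: 4-acetamidobenzenesulfonyl azide 17, CC(=O)Nc1ccc(cc1)S(=O)(=O)N=[N+]=[N-]
Why: Deacylative (Regitz-type) diazo transfer: Claisen trifluoroacetylation of the ester enolate at −78 °C (too cold for Ireland–Claisen rearrangement of the allylic ester enolate) activates the α-carbon for diazo transfer, and loss of the trifluoroacetyl group delivers the α-diazopropanoate.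

Step 9
Reactants: 19 (1R)-2-[1-(tert-butyldimethylsilyloxy)ethenyl]-3-methyl-1-(propan-2-yl)cyclopent-2-en-1-yl 2-diazopropanoate
Product: 20 tricyclic cyclopropane-fused δ-lactone (4R,6R,8S): lactone O4–C9(=O)–C8–C6–C5–C4, cyclopropane C6–C7–C8, C6–OTBS and C8–CH3 cis, C7 on the isopropyl face
Conditions: Rh2(NHCOCH3)4 (1 mol %), CH2Cl2, reflux, slow addition of 19
Reagents that add atoms: none
Why: Intramolecular rhodium-carbenoid cyclopropanation of the electron-rich enol ether (a carboxamidate catalyst favours cyclopropanation over C–H insertion and β-hydride migration) closes the temporary δ-lactone and the cyclopropane; because C8 is anchored to the β-oxygen at C4 it should add to the enol-ether face turned towards that oxygen, so that the CH2 (C7) ends on the isopropyl (α) face, and the lactone ring fixes C5 and C9 cis on the cyclopropane.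

Step 10
Reactants: 20 tricyclic cyclopropane-fused δ-lactone
Product: 21 corresponding lactol (4R,6R,8S; anomeric mixture)
Conditions: i-Bu2AlH, CH2Cl2, −78 °C; aq. KNaC4H4O6
Reagents that add atoms: none
Why: Partial reduction of a δ-lactone with i-Bu2AlH at low temperature stops at the lactol through the stable tetrahedral aluminate; the anomeric centre is destroyed in step 11.

Step 11
Reactants: 21 lactol; 22 bis(pinacolato)borylmethane
Product: 23 cis-dialkenylcyclopropane (4R,6S,8R): 1-(tert-butyldimethylsilyloxy)-1-[(5R)-5-hydroxy-2-methyl-5-(propan-2-yl)cyclopent-1-en-1-yl]-2-methyl-2-[(E)-2-(pinacolboryl)ethenyl]cyclopropane, alkenyl groups cis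
Conditions: CH2(Bpin)2, lithium 2,2,6,6-tetramethylpiperidide (2.4 equiv), THF, 0 °C; then 21, −78 to 0 °C; cold work-up
Reagents that add atoms: bis(pinacolato)borylmethane 22, CC1(C)OB(CB2OC(C)(C)C(C)(C)O2)OC1(C)C
Why: Boron–Wittig olefination: the lactolate opens to the alkoxy aldehyde, the α-boryl carbanion adds and syn B–O elimination gives the (E)-alkenylboronate (the geometry that later controls C10), which unties the tether, frees O4 and completes the cis-dialkenylcyclopropane while the cold conditions should outrun ring opening of the donor–acceptor cyclopropane carbaldehyde.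

Step 12
Reactants: 23 cis-dialkenylcyclopropane
Product: 24 6-(tert-butyldimethylsilyloxy)-10α-(pinacolboryl)dauca-5,8-dien-4β-ol
Conditions: degassed toluene (0.02 M), 90 °C
Reagents that add atoms: none
Why: Thermal [3,3]-sigmatropic (Cope) rearrangement through the boat transition state in which both alkenyl groups lie over the three-membered ring: C10 and C1 bond while the strained temporary bond C6–C8 breaks and the π-bonds move to C8=C9 and C5=C6. The closest known reaction type is the divinylcyclopropane–cycloheptadiene rearrangement of silyloxy-substituted cis-dialkenylcyclopropanes, which tolerates one inside substituent and creates quaternary carbons. The seven-membered ring is closed as a cyclopropane-to-cycloheptadiene ring expansion by bond formation between the two alkene termini, the five-membered ring being carried along unchanged. C1 is controlled by the cyclopropane configuration fixed in step 9 (C10 can reach C1 only from the face on which C8 hangs, the α-face syn to isopropyl, which places C15 β and cis to the 4-OH), and C10 by the E geometry of the alkenylboronate (boron outside the boat, hence α and trans to C15). The step needs the concerted boat pathway to outrun homolysis of the donor-substituted C6–C8 bond, which would scramble C6/C8; the silyloxy group at C6 lowers the [3,3] barrier, the cis relationship of the alkenyl groups is locked in by the former lactone, and only the C1 methyl is an inside substituent. No alkyl group bearing hydrogen stands cis to an alkenyl group on the neighbouring ring carbon, so the competing homo-1,5-hydrogen shift is excluded.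

Step 13
Reactants: 24 6-(tert-butyldimethylsilyloxy)-10α-(pinacolboryl)dauca-5,8-dien-4β-ol; 25 sodium perborate tetrahydrate
Product: 26 6-(tert-butyldimethylsilyloxy)dauca-5,8-diene-4β,10α-diol
Conditions: NaBO3·4H2O, THF/H2O, 0 °C to rt
Reagents that add atoms: sodium perborate tetrahydrate 25, [Na+].[Na+].O[B-]1(O)OO[B-](O)(O)OO1
Why: Oxidation of the secondary allylic boronate (1,2-shift of carbon from boron to oxygen with retention) gives the 10α-alcohol, and the mildly basic perborate should spare the hindered silyl enol ether.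

Step 14
Reactants: 26 6-(tert-butyldimethylsilyloxy)dauca-5,8-diene-4β,10α-diol; 27 angelic acid
Product: 28 10α-angeloyloxy-6-(tert-butyldimethylsilyloxy)dauca-5,8-dien-4β-ol
Conditions: angelic acid, 2,4,6-Cl3C6H2COCl, Et3N, toluene, rt; then 26, 75 °C
Reagents that add atoms: angelic acid 27, C/C=C(/C)C(=O)O
Why: Yamaguchi esterification through the mixed trichlorobenzoic anhydride acylates the only acylable hydroxyl (C10; C4 is tertiary) and is chosen because it transfers angelates without isomerisation to the tiglate.

Step 15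
Reactants: 28 10α-angeloyloxy-6-(tert-butyldimethylsilyloxy)dauca-5,8-dien-4β-ol
Product: 29 10α-angeloyloxy-4β-hydroxy-5α-H-dauc-8-en-6-one (trans-fused)
Conditions: Bu4NF, AcOH (1:1), THF, 0 °C
Reagents that add atoms: none
Why: Buffered fluoride cleavage of the silyl enol ether (aqueous acid is avoided because it would ionise the tertiary allylic 4-OH) gives the C6 ketone by protonation at C5; the trans-fused epimer, in which C6 is cis to the small OH and CH3 groups and not to isopropyl, is expected to be favoured, and any cis epimer should equilibrate to it through the enol.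

Step 16
Reactants: 29 10α-angeloyloxy-4β-hydroxy-5α-H-dauc-8-en-6-one
Product: 30 10α-angeloyloxydauc-8-ene-4β,6α-diol
Conditions: Me4NBH(OAc)3, MeCN/AcOH (1:1), −30 °C
Reagents that add atoms: none
Why: Evans–Saksena reduction: the borohydride binds the 4β-hydroxyl and delivers hydride intramolecularly to the β-face of the C6 carbonyl, giving the 6α-alcohol (anti 1,3-diol), while the ester and the alkenes are inert to this reagent.

Step 17
Reactants: 30 10α-angeloyloxydauc-8-ene-4β,6α-diol; 31 4-(tert-butyldimethylsilyloxy)benzoic acid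
Product: 32 10α-angeloyloxy-6α-[4-(tert-butyldimethylsilyloxy)benzoyloxy]dauc-8-en-4β-ol
Conditions: DCC, DMAP, CH2Cl2, rt
Reagents that add atoms: 4-(tert-butyldimethylsilyloxy)benzoic acid 31, CC(C)(C)[Si](C)(C)Oc1ccc(cc1)C(=O)O
Why: Steglich esterification of the secondary C6 hydroxyl; the tertiary 4-OH does not compete and the phenol is carried as its silyl ether to prevent self-acylation.

Step 18
Reactants: 32 10α-angeloyloxy-6α-[4-(tert-butyldimethylsilyloxy)benzoyloxy]dauc-8-en-4β-ol
Product: 33 10α-angeloyloxy-6α-(4-hydroxybenzoyloxy)dauc-8-en-4β-ol (CNP0273650.2)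
Conditions: Bu4NF, AcOH, THF, 0 °C
Reagents that add atoms: none
Why: Buffered fluoride cleaves the aryl silyl ether far faster than it attacks either ester, releasing the phenol without acyl migration or angelate isomerisation.

**Compound list**

1 | (S)-terpinen-4-ol, (1S)-4-methyl-1-(propan-2-yl)cyclohex-3-en-1-ol | CC1=CC[C@](O)(C(C)C)CC1 | starting material
2 | triethylsilyl trifluoromethanesulfonate | CC[Si](CC)(CC)OS(=O)(=O)C(F)(F)F | starting material
3 | (S)-terpinen-4-yl triethylsilyl ether | CC1=CC[C@](O[Si](CC)(CC)CC)(C(C)C)CC1 | intermediate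
4 | ozone | [O-][O+]=O | starting material
5 | secondary ozonide (1,2,4-trioxolane) of 3 | CC12CC[C@@](O[Si](CC)(CC)CC)(C(C)C)CC(OO1)O2 | intermediate
6 | (3S)-6-oxo-3-(propan-2-yl)-3-(triethylsilyloxy)heptanal | O=CC[C@](O[Si](CC)(CC)CC)(C(C)C)CCC(C)=O | intermediate
7 | (5R)-2-methyl-5-(propan-2-yl)-5-(triethylsilyloxy)cyclopent-1-ene-1-carbaldehyde | O=CC1=C(C)CC[C@@]1(O[Si](CC)(CC)CC)C(C)C | intermediate
8 | methylmagnesium bromide | C[Mg]Br | starting material
9 | 1-[(5R)-2-methyl-5-(propan-2-yl)-5-(triethylsilyloxy)cyclopent-1-en-1-yl]ethan-1-ol, both carbinol epimers | CC(O)C1=C(C)CC[C@@]1(O[Si](CC)(CC)CC)C(C)C | intermediate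
10 | 1-[(5R)-2-methyl-5-(propan-2-yl)-5-(triethylsilyloxy)cyclopent-1-en-1-yl]ethan-1-one | CC(=O)C1=C(C)CC[C@@]1(O[Si](CC)(CC)CC)C(C)C | intermediate
11 | 1-[(5R)-5-hydroxy-2-methyl-5-(propan-2-yl)cyclopent-1-en-1-yl]ethan-1-one | CC(=O)C1=C(C)CC[C@@]1(O)C(C)C | intermediate
12 | propanoic anhydride | CCC(=O)OC(=O)CC | starting material
13 | (1R)-2-acetyl-3-methyl-1-(propan-2-yl)cyclopent-2-en-1-yl propanoate | CC(=O)C1=C(C)CC[C@@]1(OC(=O)CC)C(C)C | intermediate
14 | tert-butyldimethylsilyl trifluoromethanesulfonate | CC(C)(C)[Si](C)(C)OS(=O)(=O)C(F)(F)F | starting material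
15 | (1R)-2-[1-(tert-butyldimethylsilyloxy)ethenyl]-3-methyl-1-(propan-2-yl)cyclopent-2-en-1-yl propanoate | C=C(O[Si](C)(C)C(C)(C)C)C1=C(C)CC[C@@]1(OC(=O)CC)C(C)C | intermediate
16 | 2,2,2-trifluoroethyl trifluoroacetate | FC(F)(F)COC(=O)C(F)(F)F | starting material
17 | 4-acetamidobenzenesulfonyl azide | CC(=O)Nc1ccc(cc1)S(=O)(=O)N=[N+]=[N-] | starting material
18 | (1R)-2-[1-(tert-butyldimethylsilyloxy)ethenyl]-3-methyl-1-(propan-2-yl)cyclopent-2-en-1-yl 4,4,4-trifluoro-2-methyl-3-oxobutanoate (present as its enolate) | C=C(O[Si](C)(C)C(C)(C)C)C1=C(C)CC[C@@]1(OC(=O)C(C)C(=O)C(F)(F)F)C(C)C | intermediate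
19 | (1R)-2-[1-(tert-butyldimethylsilyloxy)ethenyl]-3-methyl-1-(propan-2-yl)cyclopent-2-en-1-yl 2-diazopropanoate | C=C(O[Si](C)(C)C(C)(C)C)C1=C(C)CC[C@@]1(OC(=O)C(C)=[N+]=[N-])C(C)C | intermediate
20 | tricyclic cyclopropane-fused δ-lactone (4R,6R,8S), C7 on the isopropyl face, C6–OTBS cis to C8–CH3 | O=C1O[C@@]2(C(C)C)CCC(C)=C2[C@]3(O[Si](C)(C)C(C)(C)C)C[C@]13C | intermediate
21 | lactol of 20 (4R,6R,8S; anomeric mixture) | OC1O[C@@]2(C(C)C)CCC(C)=C2[C@]3(O[Si](C)(C)C(C)(C)C)C[C@]13C | intermediate
22 | bis(pinacolato)borylmethane | CC1(C)OB(CB2OC(C)(C)C(C)(C)O2)OC1(C)C | starting material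
23 | cis-dialkenylcyclopropane (4R,6S,8R) with (E)-alkenylboronate and free 4-OH | CC(C)[C@]1(O)CCC(C)=C1[C@]2(O[Si](C)(C)C(C)(C)C)C[C@]2(C)/C=C/B3OC(C)(C)C(C)(C)O3 | intermediate
24 | 6-(tert-butyldimethylsilyloxy)-10α-(pinacolboryl)dauca-5,8-dien-4β-ol | CC1(C)OB(OC1(C)C)[C@@H]2C=C(C)CC(O[Si](C)(C)C(C)(C)C)=C3[C@]2(C)CC[C@@]3(O)C(C)C | intermediate
25 | sodium perborate tetrahydrate | [Na+].[Na+].O[B-]1(O)OO[B-](O)(O)OO1 | starting material
26 | 6-(tert-butyldimethylsilyloxy)dauca-5,8-diene-4β,10α-diol | O[C@@H]1C=C(C)CC(O[Si](C)(C)C(C)(C)C)=C2[C@]1(C)CC[C@@]2(O)C(C)C | intermediate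
27 | angelic acid, (Z)-2-methylbut-2-enoic acid | C/C=C(/C)C(=O)O | starting material
28 | 10α-angeloyloxy-6-(tert-butyldimethylsilyloxy)dauca-5,8-dien-4β-ol | C/C=C(/C)C(=O)O[C@@H]1C=C(C)CC(O[Si](C)(C)C(C)(C)C)=C2[C@]1(C)CC[C@@]2(O)C(C)C | intermediate
29 | 10α-angeloyloxy-4β-hydroxy-5α-H-dauc-8-en-6-one | C/C=C(/C)C(=O)O[C@@H]1C=C(C)CC(=O)[C@@H]2[C@]1(C)CC[C@@]2(O)C(C)C | intermediate
30 | 10α-angeloyloxydauc-8-ene-4β,6α-diol | C/C=C(/C)C(=O)O[C@@H]1C=C(C)C[C@H](O)[C@@H]2[C@]1(C)CC[C@@]2(O)C(C)C | intermediate
31 | 4-(tert-butyldimethylsilyloxy)benzoic acid | CC(C)(C)[Si](C)(C)Oc1ccc(cc1)C(=O)O | starting material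
32 | 10α-angeloyloxy-6α-[4-(tert-butyldimethylsilyloxy)benzoyloxy]dauc-8-en-4β-ol | C/C=C(/C)C(=O)O[C@@H]1C=C(C)C[C@H](OC(=O)c2ccc(O[Si](C)(C)C(C)(C)C)cc2)[C@@H]2[C@]1(C)CC[C@@]2(O)C(C)C | intermediate
33 | 10α-angeloyloxy-6α-(4-hydroxybenzoyloxy)dauc-8-en-4β-ol (CNP0273650.2) | C/C=C(/C)C(=O)O[C@@H]1C=C(C)C[C@H](OC(=O)c2ccc(O)cc2)[C@@H]2[C@]1(C)CC[C@@]2(O)C(C)C | target

**Step count and risks**

Total step count: 18. Longest linear sequence: 18 steps from 1; all other numbered starting materials are purchased reagents.

Steps most likely to fail: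

Step 9. The carbenoid may rearrange by β-hydride migration to the acrylate, insert into the isopropyl C–H bond, add to the ring alkene, or cyclopropanate with the wrong facial sense. The fallback makes the cyclopropane intermolecularly under catalyst control and sets out from ketone 10. Soft enolisation (t-BuMe2SiOTf, Et3N) gives the silyloxydiene triethylsilyl ether F1. Slow addition of methyl 2-diazopropanoate with dirhodium tetrakis[N-phthaloyl-(S)-tert-leucinate] (or its enantiomer, whichever matches C4) at −78 °C cyclopropanates the enol ether to the methyl cyclopropanecarboxylate F2, the isomer with ester cis to cyclopentenyl being separated. HF·pyridine buffered with pyridine removes the triethylsilyl group selectively to give the hydroxy ester F3, and NaH in THF closes the lactone, which only the cis isomer can do. The route is rejoined at 20.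

Step 12. The inside methyl at C1 raises the [3,3] barrier, so the rearrangement may need temperatures at which the C6–C8 bond homolyses; that would epimerise the cyclopropane and erode C1/C10. The fallback is the oxyanion-accelerated variant and sets out from 23. Fluoride (Bu4NF, THF, −78 to 0 °C) unmasks the cyclopropanolate, whose [3,3] shift is expected well below room temperature and gives, after protonation of the enolate, the keto boronate F5. NaBO3 oxidation gives the hydroxy ketone F6, and Yamaguchi esterification with 27 rejoins the route at 29, replacing steps 13 to 15.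

Step 11. The hydroxy aldehyde released from 21 may decompose before olefination (ring opening of the donor–acceptor cyclopropane or retro-Claisen rearrangement to a dihydrooxepine), or the α-boryl carbanion may fail to engage the lactolate. The fallback separates homologation from boron introduction and sets out from 21. Seyferth–Gilbert homologation with the Ohira–Bestmann reagent (dimethyl (1-diazo-2-oxopropyl)phosphonate, K2CO3, MeOH, 0 °C) gives the ethynylcyclopropane F4. Hydroboration of the terminal alkyne with pinacolborane catalysed by Cp2Zr(H)Cl (syn, anti-Markovnikov) gives the (E)-alkenylboronate and rejoins the route at 23.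

**Further compounds**

F1 | step 9 | (R)-silyloxydiene triethylsilyl ether: tert-butyldimethylsilyl enol ether of 10 | C=C(O[Si](C)(C)C(C)(C)C)C1=C(C)CC[C@@]1(O[Si](CC)(CC)CC)C(C)C
F2 | step 9 | methyl (6R,8S)-cyclopropanecarboxylate with C6–OTBS, C8–CH3, ester cis to cyclopentenyl, 4-OTES | COC(=O)[C@@]1(C)C[C@@]1(O[Si](C)(C)C(C)(C)C)C2=C(C)CC[C@@]2(O[Si](CC)(CC)CC)C(C)C
F3 | step 9 | hydroxy ester: F2 without the triethylsilyl group | COC(=O)[C@@]1(C)C[C@@]1(O[Si](C)(C)C(C)(C)C)C2=C(C)CC[C@@]2(O)C(C)C
F4 | step 11 | ethynylcyclopropane (4R,6S,8R) with free 4-OH | CC(C)[C@]1(O)CCC(C)=C1[C@]2(O[Si](C)(C)C(C)(C)C)C[C@]2(C)C#C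
F5 | step 12 | 4β-hydroxy-10α-(pinacolboryl)-5α-H-dauc-8-en-6-one | CC1(C)OB(OC1(C)C)[C@@H]2C=C(C)CC(=O)[C@@H]3[C@]2(C)CC[C@@]3(O)C(C)C
F6 | step 12 | 4β,10α-dihydroxy-5α-H-dauc-8-en-6-one | O[C@@H]1C=C(C)CC(=O)[C@@H]2[C@]1(C)CC[C@@]2(O)C(C)C
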